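**Retrosynthetic overview**

- Feature used: in ring A (the prenylated benzoate ring) the carbon bearing the lactone carbonyl (a5) and the carbon bearing the diaryl ether oxygen (a6) are neighbours. The other four carbons carry the chelated OH (a4), the pyran carbon (a3), the pyran oxygen (a2) and the prenyl group (a1), which is a phloroglucinol carboxylate pattern.
- Key disconnection: a5 and a6 come from an aryloxy ynoate built on ring B; a4, a3, a2 and a1 come from the bis(silyloxy)diene of γ-prenylated methyl acetoacetate. A Diels–Alder/aromatization forms both C–C bonds, so the hindered ether oxygen is in place before ring A exists.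
- Ring B (tetraoxygenated chromene) is made from 3,4-dihydroxybenzaldehyde by two Baeyer–Villiger oxygenations, an ortho-formylation and a propargyl Claisen closure, then turned into the ynoate via trichloroethylene.
- After the key step: prenal annulation closes the ring A pyran, both allyl groups are removed together, the seven-membered lactone is closed and the methoxymethyl ether is cleaved.
- Ring order: ring B benzene (purchased) → ring B pyran → ring A benzene (key step) → ring A pyran → central dioxepinone.

Key step: step 13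

Remark on the chemistry: the target has no stereocentre. ArB stands for 5-(allyloxy)-8-(methoxymethoxy)-2,2-dimethyl-2H-chromen-6-yl. All numbered starting materials, and allyl propiolate (used only in a fallback), are assumed to be commercial.

**Route**

Step 1
Reactants: 1 3,4-dihydroxybenzaldehyde
Product: 2 3-hydroxy-4-(methoxymethoxy)benzaldehyde
Conditions: MOMCl (1.05 equiv), K2CO3 (1.1 equiv), acetone, 0 °C to rt
Reagents that add atoms: chloromethyl methyl ether (MOMCl), COCCl
Why: The hydroxyl para to the formyl group is the more acidic one, so with one equivalent of the chloride its phenoxide should be alkylated selectively (Williamson-type O-alkylation to the mixed acetal).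

Step 2
Reactants: 2 3-hydroxy-4-(methoxymethoxy)benzaldehyde; 3 3-chloro-3-methylbut-1-yne
Product: 4 4-(methoxymethoxy)-3-(2-methylbut-3-yn-2-yloxy)benzaldehyde
Conditions: K2CO3, KI, CuI (cat.), DMF, 60 °C
Reagents that add atoms: none
Why: Copper-assisted O-alkylation of the remaining phenol with the tertiary propargylic chloride is the standard way to aryl 1,1-dimethylpropargyl ethers and leaves the aldehyde and the acetal alone.

Step 3
Reactants: 4 4-(methoxymethoxy)-3-(2-methylbut-3-yn-2-yloxy)benzaldehyde
Product: 6 4-(methoxymethoxy)-3-(2-methylbut-3-yn-2-yloxy)phenol, via aryl formate 5 (not isolated)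
Conditions: mCPBA, CH2Cl2, 0 °C to rt; then K2CO3 (cat.), MeOH, rt
Reagents that add atoms: meta-chloroperoxybenzoic acid (mCPBA), OOC(=O)c1cccc(Cl)c1
Why: Baeyer–Villiger oxidation in which the para-alkoxy-substituted aryl group migrates gives the formate, which mild methanolysis cleaves, while the terminal alkyne and the acetal are inert to the peracid.

Step 4
Reactants: 6 4-(methoxymethoxy)-3-(2-methylbut-3-yn-2-yloxy)phenol
Product: 7 2-hydroxy-5-(methoxymethoxy)-4-(2-methylbut-3-yn-2-yloxy)benzaldehyde
Conditions: MgCl2, Et3N, (CH2O)n, THF, reflux; aq. HCl work-up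
Reagents that add atoms: paraformaldehyde (as formaldehyde), C=O
Why: Casnati–Skattebøl ortho-formylation through the magnesium phenoxide delivers the formyl group only ortho to the hydroxyl and to the less hindered of the two ortho carbons (the other is flanked by the tertiary ether), a second formaldehyde acting as hydride acceptor.

Step 5
Reactants: 7 2-hydroxy-5-(methoxymethoxy)-4-(2-methylbut-3-yn-2-yloxy)benzaldehyde
Product: 8 2-(allyloxy)-5-(methoxymethoxy)-4-(2-methylbut-3-yn-2-yloxy)benzaldehyde
Conditions: allyl bromide, K2CO3, DMF, 40 °C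
Reagents that add atoms: allyl bromide, C=CCBr
Why: Williamson O-allylation of the salicylaldehyde hydroxyl, the only free phenol, should proceed under carbonate conditions in a dipolar solvent despite chelation.

Step 6
Reactants: 8 2-(allyloxy)-5-(methoxymethoxy)-4-(2-methylbut-3-yn-2-yloxy)benzaldehyde
Product: 10 2-(allyloxy)-5-(methoxymethoxy)-4-(2-methylbut-3-yn-2-yloxy)phenol, via aryl formate 9 (not isolated)
Conditions: mCPBA (1.1 equiv), CH2Cl2, 0 °C; then K2CO3 (cat.), MeOH, rt
Reagents that add atoms: meta-chloroperoxybenzoic acid (mCPBA), OOC(=O)c1cccc(Cl)c1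
Why: Baeyer–Villiger oxidation of this 2,4,5-trioxygenated benzaldehyde should be much faster than epoxidation of the monosubstituted allyl alkene, and the pyran is closed only after this step so that no electron-rich chromene alkene meets the peracid.

Step 7
Reactants: 10 2-(allyloxy)-5-(methoxymethoxy)-4-(2-methylbut-3-yn-2-yloxy)phenol
Product: 12 5-(allyloxy)-8-(methoxymethoxy)-2,2-dimethyl-2H-chromen-6-ol (ArB–OH), via allenylphenol 11 (not isolated)
Conditions: DMF, 130 °C, argon
Reagents that add atoms: none
Why: Aromatic propargyl Claisen rearrangement to the only free ortho carbon, then 1,5-hydrogen shift and 6π-oxa-electrocyclization, should close the ring B pyran at a temperature at which the simple allyl aryl ether does not yet rearrange.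

Step 8
Reactants: 12 5-(allyloxy)-8-(methoxymethoxy)-2,2-dimethyl-2H-chromen-6-ol; 13 trichloroethylene
Product: 14 5-(allyloxy)-6-[(E)-1,2-dichlorovinyloxy]-8-(methoxymethoxy)-2,2-dimethyl-2H-chromene
Conditions: K2CO3, DMF, 70 °C
Reagents that add atoms: none
Why: Under carbonate base trichloroethylene loses HCl to dichloroacetylene, to which the phenoxide adds in anti fashion to give the (E)-1,2-dichlorovinyl ether, a known ynol ether precursor.

Step 9
Reactants: 14 5-(allyloxy)-6-[(E)-1,2-dichlorovinyloxy]-8-(methoxymethoxy)-2,2-dimethyl-2H-chromene; 15 allyl chloroformate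
Product: 18 allyl 3-(ArB-oxy)prop-2-ynoate, via chloroalkyne 16 (not isolated), via lithium acetylide 17 (not isolated)
Conditions: n-BuLi (2.2 equiv), THF, −78 to −40 °C; then cannulated into 15 (3 equiv), THF, −78 °C
Reagents that add atoms: none
Why: Vinylic deprotonation and loss of LiCl give the chloroalkyne, lithium–chlorine exchange gives the lithium aryloxyacetylide, and its C-acylation by inverse addition to excess chloroformate should give the ynol ether ester without a second addition.

Step 10
Reactants: 19 methyl acetoacetate; 20 prenyl bromide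
Product: 22 methyl 7-methyl-3-oxooct-6-enoate, via dianion 21 (not isolated)
Conditions: NaH, THF, 0 °C; then n-BuLi, 0 °C; then 20, 0 °C to rt; aq. HCl quench
Reagents that add atoms: none
Why: The β-ketoester dianion reacts with the allylic bromide at its more basic terminal (γ) carbon, the classical dianion γ-alkylation.

Step 11
Reactants: 22 methyl 7-methyl-3-oxooct-6-enoate
Product: 23 methyl 7-methyl-3-(trimethylsilyloxy)octa-2,6-dienoate (E/Z mixture)
Conditions: TMSCl, Et3N, toluene, rt
Reagents that add atoms: chlorotrimethylsilane (TMSCl), C[Si](C)(C)Cl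
Why: O-Silylation of the enol form of the β-ketoester with the chlorosilane and an amine base gives the silyl enol ether, whose geometry is lost in the next step.

Step 12
Reactants: 23 methyl 7-methyl-3-(trimethylsilyloxy)octa-2,6-dienoate
Product: 25 (1Z,3Z)-1-methoxy-7-methyl-1,3-bis(trimethylsilyloxy)octa-1,3,6-triene, via lithium dienolate 24 (not isolated)
Conditions: LiN(iPr)2, THF, −78 °C; then TMSCl, −78 to 0 °C
Reagents that add atoms: chlorotrimethylsilane (TMSCl), C[Si](C)(C)Cl
Why: Deprotonation at the γ-methylene gives the extended dienolate, which is silylated on the ester oxygen to give the 1-methoxy-1,3-bis(silyloxy)diene with the prenyl-bearing methylene outward (3Z), as the s-cis reactive conformation requires.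

Step 13
Reactants: 25 (1Z,3Z)-1-methoxy-7-methyl-1,3-bis(trimethylsilyloxy)octa-1,3,6-triene; 18 allyl 3-(ArB-oxy)prop-2-ynoate
Product: 27 allyl 6-(ArB-oxy)-2,4-dihydroxy-5-(3-methylbut-2-enyl)benzoate, via cycloadduct 26 (not isolated)
Conditions: 25 (3 equiv), toluene, 90 °C, sealed tube; then 0.5 M aq. citric acid, THF, rt
Reagents that add atoms: none
Why: Proposed new method: the electron-rich diene 25 (largest HOMO coefficient at C4, the carbon carrying the prenyl methylene) should bond to the β-carbon of the push–pull alkyne 18 (the aryloxy-bearing carbon, conjugate to the ester) while the ketene acetal carbon C1 bonds to the α-carbon, either as an asynchronous thermal [4+2] cycloaddition or as a Mukaiyama–Michael addition followed by closure of the allenoate onto the silyloxy-stabilized cation. Ring A is thus closed as a six-membered carbocycle in an intermolecular [4+2] mode that forms the C4–Cβ and C1–Cα bonds; cyclohexadiene 26 then expels methoxytrimethylsilane from its mixed silyl ketal, the dienone tautomerizes to the phenol and the remaining silyl ether is hydrolysed on acidic work-up, so the two transient sp3 centres of 26 vanish and no stereocentre needs control. The closest known reaction type is the Diels–Alder/aromatization of 1-alkoxy-1,3-bis(trimethylsilyloxy)-1,3-dienes with propiolates and acetylenedicarboxylates to give 2,4-dihydroxybenzoates; a 3-aryloxypropiolate has not been used as the 2π partner. The step needs regioselectivity (ester between the new chelated hydroxyl and the aryloxy group), which the matched polarity of the nucleophilic diene terminus and the electrophilic β-carbon should secure, and chemoselectivity over the allyl, chromene and prenyl alkenes, which are unactivated. The aryl ynol ether has no β-hydrogen on the oxygen substituent for retro-ene loss of ketene, so it should tolerate the temperature needed to offset the deactivating donor effect of the aryloxy group.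

Step 14
Reactants: 27 allyl 6-(ArB-oxy)-2,4-dihydroxy-5-(3-methylbut-2-enyl)benzoate; 28 3-methylbut-2-enal
Product: 30 allyl 7-(ArB-oxy)-5-hydroxy-2,2-dimethyl-8-(3-methylbut-2-enyl)-2H-chromene-6-carboxylate, via ortho-quinone methide 29 (not isolated)
Conditions: ethylenediammonium diacetate (20 mol %), toluene, reflux
Reagents that add atoms: none
Why: Amine-salt-catalysed condensation of the enal at the only free ring A carbon (between the two hydroxyls), loss of water to the ortho-quinone methide and 6π-oxa-electrocyclization (formal [3+3] chromene annulation) should close the pyran on the hydroxyl next to the prenyl group, because the other hydroxyl is locked in a hydrogen bond to the ester.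

Step 15
Reactants: 30 allyl 7-(ArB-oxy)-5-hydroxy-2,2-dimethyl-8-(3-methylbut-2-enyl)-2H-chromene-6-carboxylate
Product: 31 5-hydroxy-7-{[5-hydroxy-8-(methoxymethoxy)-2,2-dimethyl-2H-chromen-6-yl]oxy}-2,2-dimethyl-8-(3-methylbut-2-enyl)-2H-chromene-6-carboxylic acid
Conditions: Pd(PPh3)4 (5 mol %), morpholine, THF, rt; used directly
Reagents that add atoms: none
Why: Zerovalent palladium ionizes both the allyl ester and the allyl aryl ether to π-allyl complexes that morpholine captures (Tsuji–Trost deallylation), while the prenyl and chromene alkenes carry no leaving group and stay untouched.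

Step 16
Reactants: 31 5-hydroxy-7-{[5-hydroxy-8-(methoxymethoxy)-2,2-dimethyl-2H-chromen-6-yl]oxy}-2,2-dimethyl-8-(3-methylbut-2-enyl)-2H-chromene-6-carboxylic acid
Product: 32 O-methoxymethyl garcinisidone C (the depsidone with the ring B hydroxyl as its methoxymethyl ether)
Conditions: DCC, CH2Cl2 (0.005 M), 0 °C to rt
Reagents that add atoms: none
Why: Carbodiimide activation at high dilution should let the phenol ortho to the diaryl ether oxygen close the seven-membered depsidone lactone, since the only other free hydroxyl is the chelated one on the acid-bearing ring, which cannot reach the acyl carbon.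

Step 17
Reactants: 32 O-methoxymethyl garcinisidone C
Product: 33 garcinisidone C
Conditions: 3 M aq. HCl, THF, 40 °C
Reagents that add atoms: none
Why: Aqueous acid hydrolyses the phenolic methoxymethyl acetal; neither oxygen flanking the prenyl group is a free phenol, so no chroman can form, and the aryl lactone should survive dilute acid without an alcohol cosolvent.

**Compound list**

1 | 3,4-dihydroxybenzaldehyde | O=Cc1ccc(O)c(O)c1 | starting material
2 | 3-hydroxy-4-(methoxymethoxy)benzaldehyde | COCOc1ccc(C=O)cc1O | intermediate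
3 | 3-chloro-3-methylbut-1-yne | C#CC(C)(C)Cl | starting material
4 | 4-(methoxymethoxy)-3-(2-methylbut-3-yn-2-yloxy)benzaldehyde | COCOc1ccc(C=O)cc1OC(C)(C)C#C | intermediate
5 | 4-(methoxymethoxy)-3-(2-methylbut-3-yn-2-yloxy)phenyl formate | COCOc1ccc(OC=O)cc1OC(C)(C)C#C | intermediate (not isolated)
6 | 4-(methoxymethoxy)-3-(2-methylbut-3-yn-2-yloxy)phenol | COCOc1ccc(O)cc1OC(C)(C)C#C | intermediate
7 | 2-hydroxy-5-(methoxymethoxy)-4-(2-methylbut-3-yn-2-yloxy)benzaldehyde | COCOc1cc(C=O)c(O)cc1OC(C)(C)C#C | intermediate
8 | 2-(allyloxy)-5-(methoxymethoxy)-4-(2-methylbut-3-yn-2-yloxy)benzaldehyde | COCOc1cc(C=O)c(OCC=C)cc1OC(C)(C)C#C | intermediate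
9 | 2-(allyloxy)-5-(methoxymethoxy)-4-(2-methylbut-3-yn-2-yloxy)phenyl formate | COCOc1cc(OC=O)c(OCC=C)cc1OC(C)(C)C#C | intermediate (not isolated)
10 | 2-(allyloxy)-5-(methoxymethoxy)-4-(2-methylbut-3-yn-2-yloxy)phenol | COCOc1cc(O)c(OCC=C)cc1OC(C)(C)C#C | intermediate
11 | 3-(allyloxy)-6-(methoxymethoxy)-2-(3-methylbuta-1,2-dienyl)benzene-1,4-diol | COCOc1cc(O)c(OCC=C)c(C=C=C(C)C)c1O | intermediate (not isolated)
12 | 5-(allyloxy)-8-(methoxymethoxy)-2,2-dimethyl-2H-chromen-6-ol | Oc1cc(OCOC)c2c(c1OCC=C)C=CC(C)(C)O2 | intermediate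
13 | trichloroethylene | ClC=C(Cl)Cl | starting material
14 | 5-(allyloxy)-6-[(E)-1,2-dichlorovinyloxy]-8-(methoxymethoxy)-2,2-dimethyl-2H-chromene | Cl/C=C(/Cl)Oc1cc(OCOC)c2c(c1OCC=C)C=CC(C)(C)O2 | intermediate
15 | allyl chloroformate | C=CCOC(=O)Cl | starting material
16 | 5-(allyloxy)-6-(chloroethynyloxy)-8-(methoxymethoxy)-2,2-dimethyl-2H-chromene | ClC#COc1cc(OCOC)c2c(c1OCC=C)C=CC(C)(C)O2 | intermediate (not isolated)
17 | [(ArB-oxy)ethynyl]lithium | [Li]C#COc1cc(OCOC)c2c(c1OCC=C)C=CC(C)(C)O2 | intermediate (not isolated)
18 | allyl 3-{[5-(allyloxy)-8-(methoxymethoxy)-2,2-dimethyl-2H-chromen-6-yl]oxy}prop-2-ynoate | C=CCOC(=O)C#COc1cc(OCOC)c2c(c1OCC=C)C=CC(C)(C)O2 | intermediate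
19 | methyl acetoacetate | COC(=O)CC(C)=O | starting material
20 | prenyl bromide (1-bromo-3-methylbut-2-ene) | CC(C)=CCBr | starting material
21 | sodium lithium dianion of methyl acetoacetate | [Na+].[Li+].COC(=O)C=C([O-])[CH2-] | intermediate (not isolated)
22 | methyl 7-methyl-3-oxooct-6-enoate | COC(=O)CC(=O)CCC=C(C)C | intermediate
23 | methyl 7-methyl-3-(trimethylsilyloxy)octa-2,6-dienoate (E/Z mixture) | COC(=O)C=C(O[Si](C)(C)C)CCC=C(C)C | intermediate
24 | lithium dienolate of 23 | [Li+].COC([O-])=CC(O[Si](C)(C)C)=CCC=C(C)C | intermediate (not isolated)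
25 | (1Z,3Z)-1-methoxy-7-methyl-1,3-bis(trimethylsilyloxy)octa-1,3,6-triene | CO/C(O[Si](C)(C)C)=C/C(O[Si](C)(C)C)=C/CC=C(C)C | intermediate
26 | allyl 2-(ArB-oxy)-6-methoxy-3-(3-methylbut-2-enyl)-4,6-bis(trimethylsilyloxy)cyclohexa-1,4-diene-1-carboxylate (stereoisomer mixture) | COC1(O[Si](C)(C)C)C=C(O[Si](C)(C)C)C(CC=C(C)C)C(Oc2cc(OCOC)c3c(c2OCC=C)C=CC(C)(C)O3)=C1C(=O)OCC=C | intermediate (not isolated)
27 | allyl 6-(ArB-oxy)-2,4-dihydroxy-5-(3-methylbut-2-enyl)benzoate | C=CCOC(=O)c1c(O)cc(O)c(CC=C(C)C)c1Oc1cc(OCOC)c2c(c1OCC=C)C=CC(C)(C)O2 | intermediate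
28 | 3-methylbut-2-enal | CC(C)=CC=O | starting material
29 | allyl 2-(ArB-oxy)-6-hydroxy-3-(3-methylbut-2-enyl)-5-(3-methylbut-2-enylidene)-4-oxocyclohexa-1(6),2-diene-1-carboxylate | C=CCOC(=O)C1=C(O)C(=CC=C(C)C)C(=O)C(CC=C(C)C)=C1Oc1cc(OCOC)c2c(c1OCC=C)C=CC(C)(C)O2 | intermediate (not isolated)
30 | allyl 7-(ArB-oxy)-5-hydroxy-2,2-dimethyl-8-(3-methylbut-2-enyl)-2H-chromene-6-carboxylate | C=CCOC(=O)c1c(O)c2C=CC(C)(C)Oc2c(CC=C(C)C)c1Oc1cc(OCOC)c2c(c1OCC=C)C=CC(C)(C)O2 | intermediate
31 | 5-hydroxy-7-{[5-hydroxy-8-(methoxymethoxy)-2,2-dimethyl-2H-chromen-6-yl]oxy}-2,2-dimethyl-8-(3-methylbut-2-enyl)-2H-chromene-6-carboxylic acid | OC(=O)c1c(O)c2C=CC(C)(C)Oc2c(CC=C(C)C)c1Oc1cc(OCOC)c2c(c1O)C=CC(C)(C)O2 | intermediate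
32 | O-methoxymethyl garcinisidone C | CC(C)=CCc1c2c(c(O)c3c1Oc1cc(OCOC)c4c(c1OC3=O)C=CC(C)(C)O4)C=CC(C)(C)O2 | intermediate
33 | garcinisidone C | CC(C)=CCc1c2c(c(O)c3c1Oc1cc(O)c4c(c1OC3=O)C=CC(C)(C)O4)C=CC(C)(C)O2 | target

**Step count and risks**

Total: 17 steps. Longest linear sequence: 14 steps (steps 1–9 and 13–17); the diene branch (steps 10–12) joins at step 13.

Steps most likely to fail:

1. Step 13 (proposed new method). The aryloxy donor may slow bond formation so much that thermal silyl migration and desilylation of diene 25, or hydration of ynol ether 18, win the race; alternatively the first conjugate adduct may expel aryloxide instead of closing the ring. The fallback uses known chemistry, sets out from 25 and 12 and comes back at 27: the diaryl ether is made by an Ullmann condensation on a ring A bromide whose substitution pattern is fixed by the documented Diels–Alder/aromatization of such dienes with acetylenic esters, 3-halopropiolates being established dienophiles. Diene 25 is heated in toluene with allyl 3-bromoprop-2-ynoate F1 (from allyl propiolate, N-bromosuccinimide and catalytic AgNO3). The cycloadduct allyl 2-bromo-6-methoxy-3-(3-methylbut-2-enyl)-4,6-bis(trimethylsilyloxy)cyclohexa-1,4-diene-1-carboxylate F2 aromatizes on the same acidic work-up to allyl 2-bromo-4,6-dihydroxy-3-(3-methylbut-2-enyl)benzoate F3, with bromine where the aryloxy group is needed. Both hydroxyls are silylated (iPr3SiOTf, 2,6-lutidine, CH2Cl2) to give allyl 2-bromo-3-(3-methylbut-2-enyl)-4,6-bis(triisopropylsilyloxy)benzoate F4. Coupling of F4 with phenol 12 (CuI, N,N-dimethylglycine, Cs2CO3, dioxane, 100 °C), assisted by the ortho ester, gives allyl 2-(ArB-oxy)-3-(3-methylbut-2-enyl)-4,6-bis(triisopropylsilyloxy)benzoate F5, and Bu4NF buffered with AcOH in THF at 0 °C removes both silyl groups to return 27.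

2. Step 9. The acetylide or residual n-BuLi may attack the newly formed ester, n-BuLi may metalate next to the allyl ether oxygen, and the push–pull alkyne may be hydrated during work-up. The fallback sets out from 14 and comes back at 18: the acetylide 17 is generated as before but quenched with methanol to give the isolable terminal ynol ether 5-(allyloxy)-6-(ethynyloxy)-8-(methoxymethoxy)-2,2-dimethyl-2H-chromene F6. This is converted to 18 by copper-catalysed carboxylative coupling (CuI cat., Cs2CO3, CO2 at 1 atm, allyl bromide, DMF, rt), so the ester carbon comes from CO2 and no organolithium is present when the sensitive ynoate forms.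

3. Step 14. The pyran may close on the ester-chelated hydroxyl, the free hydroxyl may cyclize onto the neighbouring prenyl alkene at reflux, or condensation on the fully substituted ring may stall. The fallback sets out from 27 and comes back at 30: the non-chelated hydroxyl is O-alkylated with 3-chloro-3-methylbut-1-yne 3 (CuCl2·2H2O cat., DBU, MeCN, 0 °C) to give allyl 6-(ArB-oxy)-2-hydroxy-4-(2-methylbut-3-yn-2-yloxy)-5-(3-methylbut-2-enyl)benzoate F7. Heating in DMF at 130 °C then effects the aromatic propargyl Claisen rearrangement to the only free ortho carbon, passing through the allenylphenol allyl 6-(ArB-oxy)-2,4-dihydroxy-3-(3-methylbuta-1,2-dienyl)-5-(3-methylbut-2-enyl)benzoate F8, which closes to 30; the pyran oxygen is then fixed by the site of O-alkylation.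

**Further compounds**

F1 | step 13 | allyl 3-bromoprop-2-ynoate | C=CCOC(=O)C#CBr
F2 | step 13 | allyl 2-bromo-6-methoxy-3-(3-methylbut-2-enyl)-4,6-bis(trimethylsilyloxy)cyclohexa-1,4-diene-1-carboxylate | COC1(O[Si](C)(C)C)C=C(O[Si](C)(C)C)C(CC=C(C)C)C(Br)=C1C(=O)OCC=C
F3 | step 13 | allyl 2-bromo-4,6-dihydroxy-3-(3-methylbut-2-enyl)benzoate | C=CCOC(=O)c1c(O)cc(O)c(CC=C(C)C)c1Br
F4 | step 13 | allyl 2-bromo-3-(3-methylbut-2-enyl)-4,6-bis(triisopropylsilyloxy)benzoate | C=CCOC(=O)c1c(O[Si](C(C)C)(C(C)C)C(C)C)cc(O[Si](C(C)C)(C(C)C)C(C)C)c(CC=C(C)C)c1Br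
F5 | step 13 | allyl 2-(ArB-oxy)-3-(3-methylbut-2-enyl)-4,6-bis(triisopropylsilyloxy)benzoate | C=CCOC(=O)c1c(O[Si](C(C)C)(C(C)C)C(C)C)cc(O[Si](C(C)C)(C(C)C)C(C)C)c(CC=C(C)C)c1Oc1cc(OCOC)c2c(c1OCC=C)C=CC(C)(C)O2
F6 | step 9 | 5-(allyloxy)-6-(ethynyloxy)-8-(methoxymethoxy)-2,2-dimethyl-2H-chromene | C#COc1cc(OCOC)c2c(c1OCC=C)C=CC(C)(C)O2
F7 | step 14 | allyl 6-(ArB-oxy)-2-hydroxy-4-(2-methylbut-3-yn-2-yloxy)-5-(3-methylbut-2-enyl)benzoate | C=CCOC(=O)c1c(O)cc(OC(C)(C)C#C)c(CC=C(C)C)c1Oc1cc(OCOC)c2c(c1OCC=C)C=CC(C)(C)O2
F8 | step 14 | allyl 6-(ArB-oxy)-2,4-dihydroxy-3-(3-methylbuta-1,2-dienyl)-5-(3-methylbut-2-enyl)benzoate | C=CCOC(=O)c1c(O)c(C=C=C(C)C)c(O)c(CC=C(C)C)c1Oc1cc(OCOC)c2c(c1OCC=C)C=CC(C)(C)O2
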